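The bicyclo[3.2.1]oct-3-ene-2,8-dione core is read as the ring-expanded isomer of a quinone–stilbene [2+2] adduct. The bond C1–C7 of the target is benzylic to the 4-hydroxyphenyl ring and α to both carbonyls C2 and C8; the same donor–acceptor polarity makes the C4–C7 bond of cyclobutane 5 (ring C4–C5–C6–C7, fused to a 2-methoxy-enedione) ionise under TiCl4. Recapture of C7 by enol-ether carbon C1 expands the four-membered ring to cyclopentanone C1–C8–C5–C6–C7, closes the bicycle, sets C1 and C7 and unveils the C2 ketone. C5 and C6 come from an enantioselective [2+2]; C3–OH and C4–Cl are then exchanged for H and styryl.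

Key step: step 4

Remark: atom labels C1–C8 are those of the bicyclo[3.2.1]octene core of the target (C1 between the two carbonyls, C2 enone carbonyl, C4 styryl-bearing, C6/C7 aryl-bearing, C8 bridging carbonyl) and are carried back into every intermediate. In quinone 2, C3 is the carbonyl between C–OMe (C2) and C–Cl (C4), C8 is the other carbonyl, and C1 and C5 are the two CH carbons. TBS = tert-butyldimethylsilyl.

Assumption: the titanium complex of (4S,5S)-TADDOL is taken to expose the quinone face that leads to 5 as drawn; if the sense of induction is the opposite one, the (4R,5R) ligand is used.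

Step 1
Reactants: 1 2-chloro-6-methoxyphenol
Product: 2 2-chloro-6-methoxy-1,4-benzoquinone
Conditions: ON(SO3K)2 (Fremy's salt), KH2PO4, H2O/acetone, 0 °C to rt
Reagents that add atoms: potassium nitrosodisulfonate, [O]N(S(=O)(=O)[O-])S(=O)(=O)[O-].[K+].[K+]
Why: Teuber oxidation, in which the phenoxyl radical is trapped at the free para position by a second nitroxyl radical and collapses to the p-quinone without creating a stereocenter.

Step 2
Reactants: 3 (E)-resveratrol
Product: 4 (E)-3,5,4'-tris(tert-butyldimethylsilyloxy)stilbene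
Conditions: TBSCl, imidazole, DMF, rt
Reagents that add atoms: tert-butyldimethylsilyl chloride, CC(C)(C)[Si](C)(C)Cl
Why: Imidazole-promoted silylation of the three phenols, which keeps the 4-oxygenated ring a strong π-donor, should tolerate TiCl4 at −78 °C and allows one mild global deprotection at the end.

Step 3
Reactants: 2 2-chloro-6-methoxy-1,4-benzoquinone; 4 (E)-3,5,4'-tris(tert-butyldimethylsilyloxy)stilbene
Product: 5 (1S,6R,7S,8R)-1-chloro-3-methoxy-7-[3,5-bis(TBS-oxy)phenyl]-8-[4-(TBS-oxy)phenyl]bicyclo[4.2.0]oct-3-ene-2,5-dione (cis-fused, 7-aryl on the concave face, 8-aryl trans to it)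
Conditions: TiCl4, Ti(OiPr)4, (4S,5S)-TADDOL (premixed), CH2Cl2, −78 °C
Reagents that add atoms: none
Why: Lewis acid-promoted stepwise quinone–styrene [2+2] cycloaddition, in which the chiral titanium centre chelates the C3 carbonyl and the C2 methoxy oxygen of 2, the stilbene carbon β to the 4-silyloxyphenyl ring adds to C5, the resulting 4-silyloxybenzyl cation collapses onto the α-chloro titanium enolate carbon C4, the TADDOLate ligand selects the quinone face (absolute configuration of C5 and C6), the approach with the cation-bearing aryl stacked over the quinone fixes the C5/C6 relative configuration and the E-alkene gives trans aryl groups.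

Step 4
Reactants: 5 the cyclobutane-fused chloro-methoxy-enedione
Product: 8 (1S,5R,6S,7S)-4-chloro-3-hydroxy-6-[3,5-bis(TBS-oxy)phenyl]-7-[4-(TBS-oxy)phenyl]bicyclo[3.2.1]oct-3-ene-2,8-dione (6-aryl exo, 7-aryl endo; enol form of the 2,3-diketone), via benzylic cation–titanium enolate zwitterion 6 (not isolated), via bicyclic O-methyloxocarbenium ion 7 (not isolated)
Conditions: TiCl4 (3 equiv), CH2Cl2, −78 °C, then aq. NaHCO3 at −78 °C
Reagents that add atoms: none
Why: TiCl4 chelates the C3 carbonyl and the C2 methoxy oxygen and heterolyses the strained donor–acceptor bond C4–C7 (C7 bears the 4-silyloxyphenyl donor, C4 is α to the C3 carbonyl) to zwitterion 6, whose benzylic cation is recaptured by the enol-ether carbon C1 to give oxocarbenium ion 7; chloride then removes the O-methyl group, which makes the sequence irreversible and leaves the C2 ketone and the C3 titanium enolate (diosphenol 8 after work-up). The closest known reaction type is the Lewis acid-promoted conversion of quinone–styrene [2+2] adducts into formal [5+2] adducts, a cationic ring expansion of an aryl cyclobutane to a cyclopentanone. The single new bond C1–C7 closes the five-membered ring C1–C8–C5–C6–C7 in a 5-(enolexo)-exo-trig sense (the C1=C2 enol-ether bond stays outside that ring) and at the same time the seven-membered ring C1–C2–C3–C4–C5–C6–C7 in a 7-(enolendo)-exo-trig sense, which completes the bicyclo[3.2.1]octene. C5 and C6 are carried over unchanged from 5; C1 is dictated by the two-atom tether C5–C6, which lets C7 reach C1 only on the ring face that already carries C6, and C7 is set by the cation closing with its aryl group endo (over the titanium dienolate) and trans to the C6 aryl group. The step needs closure at carbon C1 and not at the C8 carbonyl oxygen (which after loss of H5 would give an aromatic dihydrobenzofuranol) or back at C4; the aprotic medium at −78 °C, the nucleophilic methoxy enol ether and the irreversible demethylation of 7 should secure this.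

Step 5
Reactants: 8 the 4-chloro-3-hydroxy bicyclic enedione
Product: 9 (1S,5R,6S,7S)-4-chloro-6-[3,5-bis(TBS-oxy)phenyl]-7-[4-(TBS-oxy)phenyl]-2,8-dioxobicyclo[3.2.1]oct-3-en-3-yl trifluoromethanesulfonate
Conditions: Tf2O, 2,6-lutidine, CH2Cl2, −78 °C
Reagents that add atoms: trifluoromethanesulfonic anhydride, O=S(=O)(OS(=O)(=O)C(F)(F)F)C(F)(F)F
Why: O-sulfonylation of the acidic diosphenol hydroxyl with a non-nucleophilic base gives the enol triflate without touching a stereocenter or the β-diketone.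

Step 6
Reactants: 9 the C3 enol triflate
Product: 10 (1R,5R,6S,7S)-4-chloro-6-[3,5-bis(TBS-oxy)phenyl]-7-[4-(TBS-oxy)phenyl]bicyclo[3.2.1]oct-3-ene-2,8-dione
Conditions: Pd(OAc)2 (5 mol%), dppp, Et3SiH, DMF, 40 °C
Reagents that add atoms: none
Why: Palladium-catalysed hydride-transfer reduction of an enol triflate (oxidative addition into C3–OTf, Si–H transmetalation, C–H reductive elimination), for which the triflate should insert much faster than the vinyl chloride under a bidentate arylphosphine at 40 °C.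

Step 7
Reactants: 10 the β-chloroenone; 11 4-(tert-butyldimethylsilyloxy)styrene
Product: 12 (1R,5S,6S,7S)-6-[3,5-bis(TBS-oxy)phenyl]-7-[4-(TBS-oxy)phenyl]-4-[(E)-2-(4-(TBS-oxy)phenyl)ethenyl]bicyclo[3.2.1]oct-3-ene-2,8-dione
Conditions: Pd2(dba)3 (2.5 mol%), P(t-Bu)3·HBF4, Cy2NMe, 1,4-dioxane, 70 °C
Reagents that add atoms: none
Why: Mizoroki–Heck reaction of the activated β-chloroenone with the styrene under an electron-rich bulky phosphine and a non-nucleophilic amine, in which syn-insertion and syn-β-hydride elimination give the (E)-diene.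

Step 8
Reactants: 12 the tetrakis-TBS ether of the target
Product: 13 (1R,5S,6S,7S)-6-(3,5-dihydroxyphenyl)-7-(4-hydroxyphenyl)-4-[(E)-2-(4-hydroxyphenyl)ethenyl]bicyclo[3.2.1]oct-3-ene-2,8-dione
Conditions: HF·pyridine, pyridine, THF, 0 °C to rt
Reagents that add atoms: none
Why: Fluoride cleavage of the four aryl silyl ethers under buffered, weakly acidic conditions, which avoids free phenoxide (retro-Michael opening of C1–C7) and strong acid (rearrangement to a dihydrobenzofuran).

Compound list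
1 | 2-chloro-6-methoxyphenol | COc1cccc(Cl)c1O | starting material
2 | 2-chloro-6-methoxy-1,4-benzoquinone | COC1=CC(=O)C=C(Cl)C1=O | intermediate
3 | (E)-resveratrol, 5-[(E)-2-(4-hydroxyphenyl)ethenyl]benzene-1,3-diol | Oc1ccc(/C=C/c2cc(O)cc(O)c2)cc1 | starting material
4 | (E)-3,5,4'-tris(tert-butyldimethylsilyloxy)stilbene | CC(C)(C)[Si](C)(C)Oc1ccc(/C=C/c2cc(O[Si](C)(C)C(C)(C)C)cc(O[Si](C)(C)C(C)(C)C)c2)cc1 | intermediate
5 | (1S,6R,7S,8R)-1-chloro-3-methoxy-7-[3,5-bis(TBS-oxy)phenyl]-8-[4-(TBS-oxy)phenyl]bicyclo[4.2.0]oct-3-ene-2,5-dione | COC1=CC(=O)[C@H]2[C@@H](c3cc(O[Si](C)(C)C(C)(C)C)cc(O[Si](C)(C)C(C)(C)C)c3)[C@H](c3ccc(O[Si](C)(C)C(C)(C)C)cc3)[C@@]2(Cl)C1=O | intermediate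
6 | ring-opened zwitterion: C7 4-silyloxybenzyl cation, C3 tetrachlorotitanate enolate (not isolated) | COC1=CC(=O)[C@@H]([C@@H](c2cc(O[Si](C)(C)C(C)(C)C)cc(O[Si](C)(C)C(C)(C)C)c2)[CH+]c2ccc(O[Si](C)(C)C(C)(C)C)cc2)C(Cl)=C1O[Ti-](Cl)(Cl)(Cl)Cl | intermediate
7 | bicyclo[3.2.1] C2 O-methyloxocarbenium ion with C3 tetrachlorotitanate enolate (not isolated) | C[O+]=C1C(O[Ti-](Cl)(Cl)(Cl)Cl)=C(Cl)[C@H]2C(=O)[C@@H]1[C@@H](c1ccc(O[Si](C)(C)C(C)(C)C)cc1)[C@@H]2c1cc(O[Si](C)(C)C(C)(C)C)cc(O[Si](C)(C)C(C)(C)C)c1 | intermediate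
8 | (1S,5R,6S,7S)-4-chloro-3-hydroxy-6-[3,5-bis(TBS-oxy)phenyl]-7-[4-(TBS-oxy)phenyl]bicyclo[3.2.1]oct-3-ene-2,8-dione | O=C1C(O)=C(Cl)[C@H]2C(=O)[C@@H]1[C@@H](c1ccc(O[Si](C)(C)C(C)(C)C)cc1)[C@@H]2c1cc(O[Si](C)(C)C(C)(C)C)cc(O[Si](C)(C)C(C)(C)C)c1 | intermediate
9 | (1S,5R,6S,7S)-4-chloro-6-[3,5-bis(TBS-oxy)phenyl]-7-[4-(TBS-oxy)phenyl]-2,8-dioxobicyclo[3.2.1]oct-3-en-3-yl trifluoromethanesulfonate | O=C1C(OS(=O)(=O)C(F)(F)F)=C(Cl)[C@H]2C(=O)[C@@H]1[C@@H](c1ccc(O[Si](C)(C)C(C)(C)C)cc1)[C@@H]2c1cc(O[Si](C)(C)C(C)(C)C)cc(O[Si](C)(C)C(C)(C)C)c1 | intermediate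
10 | (1R,5R,6S,7S)-4-chloro-6-[3,5-bis(TBS-oxy)phenyl]-7-[4-(TBS-oxy)phenyl]bicyclo[3.2.1]oct-3-ene-2,8-dione | O=C1C=C(Cl)[C@H]2C(=O)[C@@H]1[C@@H](c1ccc(O[Si](C)(C)C(C)(C)C)cc1)[C@@H]2c1cc(O[Si](C)(C)C(C)(C)C)cc(O[Si](C)(C)C(C)(C)C)c1 | intermediate
11 | 4-(tert-butyldimethylsilyloxy)styrene | C=Cc1ccc(O[Si](C)(C)C(C)(C)C)cc1 | starting material
12 | (1R,5S,6S,7S)-6-[3,5-bis(TBS-oxy)phenyl]-7-[4-(TBS-oxy)phenyl]-4-[(E)-2-(4-(TBS-oxy)phenyl)ethenyl]bicyclo[3.2.1]oct-3-ene-2,8-dione | O=C1C=C(/C=C/c2ccc(O[Si](C)(C)C(C)(C)C)cc2)[C@H]2C(=O)[C@@H]1[C@@H](c1ccc(O[Si](C)(C)C(C)(C)C)cc1)[C@@H]2c1cc(O[Si](C)(C)C(C)(C)C)cc(O[Si](C)(C)C(C)(C)C)c1 | intermediate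
13 | (1R,5S,6S,7S)-6-(3,5-dihydroxyphenyl)-7-(4-hydroxyphenyl)-4-[(E)-2-(4-hydroxyphenyl)ethenyl]bicyclo[3.2.1]oct-3-ene-2,8-dione | O=C1C=C(/C=C/c2ccc(O)cc2)[C@H]2C(=O)[C@@H]1[C@@H](c1ccc(O)cc1)[C@@H]2c1cc(O)cc(O)c1 | target

Total step count: 8. Longest linear sequence: 7 steps (steps 1, 3, 4, 5, 6, 7, 8; the branch through step 2 is equally long).

Steps most likely to fail

Step 4 (key step). After heterolysis the zwitterion may lose H5, aromatise and close through the C8 oxygen to a dihydrobenzofuranol. It may also dissociate completely by retro-Michael cleavage and so erode the C5/C6 configuration, and silyl ethers may be lost if the mixture warms. Fallback: leave out the isolated cyclobutane and unite 2 and 4 directly in a perezone-type formal [5+2] cycloaddition. A titanium promoter derived from the TADDOL enantiomer that gives 8 is made chloride-rich (TiCl4 in excess over Ti(OiPr)4) in CH2Cl2 at −78 °C with a cold quench, so that the first-formed bicyclic oxocarbenium ion is O-demethylated before any four-membered ring is formed. This sets out from 2 and 4, rejoins the route at 8 and makes no new isolated compound.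

Step 3. Facial discrimination by the chiral titanium complex may be weak with the bulky stilbene, the bis-silyloxy arene may attack the activated quinone in a Friedel–Crafts sense, or the stilbene may add at C–Cl with loss of chloride. Fallback: give up asymmetric induction and resolve. 2 and 4 are joined with achiral TiCl4/Ti(OiPr)4 to the racemic cyclobutane, that is 5 together with its mirror image, the (1R,6S,7R,8S)-cyclobutane F1. The ring expansion of step 4 then gives the racemic diosphenol, that is 8 together with the (1R,5S,6R,7R)-diosphenol F2. The enantiomers are separated by preparative HPLC on a cellulose tris(3,5-dimethylphenylcarbamate) phase. This sets out from 2 and 4 and returns at 8.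

Step 6. Palladium may insert into the activated C4–Cl bond in competition with C3–OTf, or hydride may be delivered 1,4 to the enone with loss of chloride. Fallback: reverse the order of the two palladium steps so that no C–Cl bond is present when the triflate is reduced. From 8, acetylation (Ac2O, pyridine) gives the 4-chloro enol acetate F3. Mizoroki–Heck coupling of F3 with 11 (Pd2(dba)3, P(t-Bu)3·HBF4, Cy2NMe) gives the 4-styryl enol acetate F4. Ammonolysis (NH3, MeOH, 0 °C) frees the 4-styryl diosphenol F5, and Tf2O/2,6-lutidine gives the 4-styryl enol triflate F6. Reduction of F6 with Pd(OAc)2/PPh3/HCO2H/Et3N gives 12, where the route is rejoined.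

Further compounds
F0 | step 4 | none | none
F1 | step 3 | (1R,6S,7R,8S)-1-chloro-3-methoxy-7-[3,5-bis(TBS-oxy)phenyl]-8-[4-(TBS-oxy)phenyl]bicyclo[4.2.0]oct-3-ene-2,5-dione (mirror image of 5) | COC1=CC(=O)[C@@H]2[C@H](c3cc(O[Si](C)(C)C(C)(C)C)cc(O[Si](C)(C)C(C)(C)C)c3)[C@@H](c3ccc(O[Si](C)(C)C(C)(C)C)cc3)[C@]2(Cl)C1=O
F2 | step 3 | (1R,5S,6R,7R)-4-chloro-3-hydroxy-6-[3,5-bis(TBS-oxy)phenyl]-7-[4-(TBS-oxy)phenyl]bicyclo[3.2.1]oct-3-ene-2,8-dione (mirror image of 8) | O=C1C(O)=C(Cl)[C@@H]2C(=O)[C@H]1[C@H](c1ccc(O[Si](C)(C)C(C)(C)C)cc1)[C@H]2c1cc(O[Si](C)(C)C(C)(C)C)cc(O[Si](C)(C)C(C)(C)C)c1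
F3 | step 6 | 4-chloro-6-[3,5-bis(TBS-oxy)phenyl]-7-[4-(TBS-oxy)phenyl]-2,8-dioxobicyclo[3.2.1]oct-3-en-3-yl acetate (configuration as in 8) | O=C1C(OC(C)=O)=C(Cl)[C@H]2C(=O)[C@@H]1[C@@H](c1ccc(O[Si](C)(C)C(C)(C)C)cc1)[C@@H]2c1cc(O[Si](C)(C)C(C)(C)C)cc(O[Si](C)(C)C(C)(C)C)c1
F4 | step 6 | 6-[3,5-bis(TBS-oxy)phenyl]-7-[4-(TBS-oxy)phenyl]-4-[(E)-2-(4-(TBS-oxy)phenyl)ethenyl]-2,8-dioxobicyclo[3.2.1]oct-3-en-3-yl acetate (configuration as in 12) | O=C1C(OC(C)=O)=C(/C=C/c2ccc(O[Si](C)(C)C(C)(C)C)cc2)[C@H]2C(=O)[C@@H]1[C@@H](c1ccc(O[Si](C)(C)C(C)(C)C)cc1)[C@@H]2c1cc(O[Si](C)(C)C(C)(C)C)cc(O[Si](C)(C)C(C)(C)C)c1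
F5 | step 6 | 3-hydroxy-6-[3,5-bis(TBS-oxy)phenyl]-7-[4-(TBS-oxy)phenyl]-4-[(E)-2-(4-(TBS-oxy)phenyl)ethenyl]bicyclo[3.2.1]oct-3-ene-2,8-dione (configuration as in 12) | O=C1C(O)=C(/C=C/c2ccc(O[Si](C)(C)C(C)(C)C)cc2)[C@H]2C(=O)[C@@H]1[C@@H](c1ccc(O[Si](C)(C)C(C)(C)C)cc1)[C@@H]2c1cc(O[Si](C)(C)C(C)(C)C)cc(O[Si](C)(C)C(C)(C)C)c1
F6 | step 6 | 6-[3,5-bis(TBS-oxy)phenyl]-7-[4-(TBS-oxy)phenyl]-4-[(E)-2-(4-(TBS-oxy)phenyl)ethenyl]-2,8-dioxobicyclo[3.2.1]oct-3-en-3-yl trifluoromethanesulfonate (configuration as in 12) | O=C1C(OS(=O)(=O)C(F)(F)F)=C(/C=C/c2ccc(O[Si](C)(C)C(C)(C)C)cc2)[C@H]2C(=O)[C@@H]1[C@@H](c1ccc(O[Si](C)(C)C(C)(C)C)cc1)[C@@H]2c1cc(O[Si](C)(C)C(C)(C)C)cc(O[Si](C)(C)C(C)(C)C)c1
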